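One reciprocal molar-hour is the unit in which I judge this flask, the unit of a step-growth constant with unequal charges.

| flask | starting material | reagent in the second phase | remark | time | volume of the second phase over the first |
|---|---|---|---|---|---|
| teal | 20 mM | 24 mM | the very flask that is asked about, followed so far |  |  |
| blue | 20 mM | 12 mM | run made earlier |  |  |
| flask | 20 mM | 24.0 mM |  | 25 h | 0.50 |

- teal (time / h: target / %, starting material / %): 0.833: 10.1, 64.9; 2.50: 33.9, 40.8; 4.00: 50.1, 30.4; 6.00: 64.5, 21.6; 10.0: 78.6, 12.4; 12.0: 82.4, 9.0
- blue (time / h: target / %, starting material / %): 3.00: 22.3, 50.7; 6.00: 35.3, 39.9; 8.00: 41.7, 37.4; 12.0: 49.6, 31.7; 15.0: 51.1, 28.7; 20.0: 52.7, 26.4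

(scatter of a reading: 0.5 percentage points)

- in the second phase: reagent in the second phase; everything else is in the first
- charges count per volume of the first phase; a concentration in a rate is the amount of a species over the volume of its own phase; every rate counts per litre of the first phase
- the numbers in the tables scatter by 0.5 percentage points (one standard deviation)
- the earlier runs hold the two phases in the same ratio of volumes as the flask asked about

* how much target there is at 25 h, in percent of the starting material charged
* the change that raises the amount of target at 25 h, in percent of the starting material charged most ("none" if none brings more than 2 percentage points) (ash / alder / none)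
* amount of target at 25 h, in percent of the starting material charged, after ash

I build the flask one process at a time. First I take the main step, with the rate proportional to reagent left times material not yet target. Starting material is the limiting reagent, since its 20 mM is less than the 24.0 mM of reagent. Integrated, the logarithm of reagent left over material not yet target then climbs in a straight line. Its hourly rise divided by the excess of reagent is my apparent second-order constant, read from the teal run between 6.00 h and 12.0 h: 13.0 M⁻¹ h⁻¹. Continued to 25 h, the quotient reaches 4.20, which means 93.8% target.

Next I add the unseen holding form. Teal's balance lacks 25 percentage points at 2.50 h, but my pool already counts that material as not yet target, so the number stays and the constant becomes an apparent one.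

Then I add a loss of reagent, as a working assumption of mine. At its last reading, 20.0 h, the blue run's target stands 1.46 mM short of its reagent charge. Taking that much from the reagent narrows the excess and gives a quotient of 2.65, so I commit to 92.3%. Doubling the reagent widens the excess from 4.00 mM to 28.0 mM, so I choose alder.

The forecast says 92.5% (90% to 95%), alder, and 93% after ash (90.5% to 97%), on the ground that “Chemistry, not transfer, appears to limit”.

The flask gives 91.7%, against my 92.3%; the best change is alder, which adds 6.3 points, while ash adds 1.1 points and ends at 92.8%.

    reagent in the reaction phase ⇌ reagent in the second phase, rate k1*([reagent in the reaction phase] - [reagent in the second phase]/K1) per volume of the first phase (partition coefficient = 2.60, kL = 0.440 h⁻¹)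
    starting material + reagent in the reaction phase → target (k = 73.0 M⁻¹ h⁻¹)
    starting material + target → side product (k = 0.740 M⁻¹ h⁻¹)
    starting material ⇌ dormant form (K = 0.510, k = 0.600 h⁻¹)

In the flask the main step has 62% of its turnover up to 25 h behind it by 5.00 h, and the dormant form stands at 24.4% at 2.50 h and at 1.05% at 25.0 h. At 25.0 h the flask holds 1.9% starting material and 5.40% side product, counted as two. Carried to the same flask with 12 mM starting material, 13.0 M⁻¹ h⁻¹ gives 99.0% target at 25 h, and that neighbour holds 97.6%.

The numbers in the tables were computed on assumed constants; the scatter is artificial.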